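**Retrosynthetic overview**

Ring atoms carry germacrane numbers: ring C1–C10, C4 the methyl carbinol, C5 the CHOH, C6 the angelate carbon, C7 bearing the C11 carbinol, C10 bearing a methyl.
1. The plan rests on the bare hydrocarbon arc C10–C1–C2–C3 of the ten-membered ring, which lies opposite the crowded oxygenated tetrad C4–C7. Its C1–C2 bond is the least hindered bond of the ring and is made last, by ring-closing metathesis of an acyclic diene (vinyl on C10, allyl on C4) that already holds all five stereocentres.
2. The diene comes from an Evans syn aldol (C6–C7 bond) between the oxazolidinone imide of (R)-5-methylhept-6-enoic acid (C10 from (R)-citronellene) and a dioxolane aldehyde carrying C4 and C5, followed by twofold methyl addition at C11.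
3. The aldehyde comes from a Sharpless kinetic resolution/epoxidation of an isopropenyl carbinol (sets C4 and C5) and vinyl-cuprate opening of the epoxide (makes C3–C2, the allyl group).
4. Ring order: the dioxolane ring (step 10) is formed first, the ten-membered carbocycle second (step 16). Hydrogenation, angeloylation of O6 and acetonide hydrolysis finish the route.

Key step: step 16

Remark: the geometry of the C1=C2 bond of 24 is not controlled and is drawn Z; this is immaterial because step 17 saturates it. No silyl groups are carried on O6 and O11, since a free tertiary alcohol and a free secondary alcohol are tolerated in steps 15–18.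

**Route**

Step 1
Reactants: 1 (R)-β-citronellene [(R)-3,7-dimethylocta-1,6-diene]
Product: 2 (3R)-6,7-epoxy-3,7-dimethyloct-1-ene (both epoxide epimers)
Conditions: mCPBA (1.05 equiv), CH2Cl2, 0 °C
Reagents that add atoms: mCPBA (3-chloroperoxybenzoic acid), OOC(=O)c1cccc(Cl)c1
Why: Prilezhaev epoxidation should take the electron-rich trisubstituted alkene far faster than the vinyl group and leaves the methyl-bearing stereocentre (later C10) untouched, while the epoxide configuration is irrelevant because that carbon is cleaved next.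

Step 2
Reactants: 2 (3R)-6,7-epoxy-3,7-dimethyloct-1-ene
Product: 4 (R)-4-methylhex-5-enal, via diol 3 (not isolated)
Conditions: H5IO6 (1.2 equiv), THF/H2O, 0 °C → rt
Reagents that add atoms: none
Why: acid-mediated epoxide hydrolysis followed by Malaprade glycol cleavage should excise the isopropylidene carbon as acetone and leave the aldehyde whose carbonyl carbon becomes C7, with the vinyl group inert to periodic acid.

Step 3
Reactants: 4 (R)-4-methylhex-5-enal
Product: 5 (R)-1-methoxy-5-methylhepta-1,6-diene (E/Z mixture)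
Conditions: Ph3P(CH2OMe)Cl, KOtBu, THF, 0 °C → rt
Reagents that add atoms: (methoxymethyl)triphenylphosphonium chloride, COC[P+](c1ccccc1)(c1ccccc1)c1ccccc1.[Cl-]
Why: Wittig methoxymethylenation of an unhindered aldehyde adds the single carbon that becomes C11, and the enol ether geometry does not matter.

Step 4
Reactants: 5 (R)-1-methoxy-5-methylhepta-1,6-diene
Product: 6 (R)-5-methylhept-6-enal
Conditions: 2 M aq HCl, THF, rt
Reagents that add atoms: water, O
Why: acid-catalysed enol ether hydrolysis should unveil the homologated aldehyde without touching the remote stereocentre or the terminal alkene.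

Step 5
Reactants: 6 (R)-5-methylhept-6-enal
Product: 7 (R)-5-methylhept-6-enoic acid
Conditions: NaClO2, NaH2PO4, 2-methyl-2-butene, t-BuOH/H2O, rt
Reagents that add atoms: sodium chlorite, [Na+].[O-]Cl=O
Why: Pinnick oxidation is selective for the aldehyde, and the scavenger alkene traps hypochlorous acid so that the vinyl group survives.

Step 6
Reactants: 7 (R)-5-methylhept-6-enoic acid; 8 (R)-4-benzyloxazolidin-2-one
Product: 10 (R)-4-benzyl-3-[(R)-5-methylhept-6-enoyl]oxazolidin-2-one, via mixed pivalic anhydride 9 (not isolated)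
Conditions: PivCl, Et3N, THF, −20 °C; then 8, LiCl, −20 °C → rt
Reagents that add atoms: none
Why: N-acylation of the oxazolidinone through a mixed anhydride should occur at the unhindered acyl carbon (the pivaloyl carbonyl is shielded), with LiCl activating the carbamate nitrogen under mild conditions.

Step 7
Reactants: 11 (tert-butyldimethylsilyloxy)acetaldehyde
Product: 12 racemic 1-[(tert-butyldimethylsilyl)oxy]-3-methylbut-3-en-2-ol
Conditions: CH2=C(CH3)MgBr (1.2 equiv), THF, −78 → 0 °C; aq NH4Cl
Reagents that add atoms: isopropenylmagnesium bromide, C=C(C)[Mg]Br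
Why: Grignard 1,2-addition to the aldehyde gives the racemic 2-substituted secondary allylic alcohol that is the substrate class for the resolution in step 8, and the cold magnesium alkoxide should not trigger silyl migration.

Step 8
Reactants: 12 racemic 1-[(tert-butyldimethylsilyl)oxy]-3-methylbut-3-en-2-ol
Product: 13 (S)-2-[(tert-butyldimethylsilyl)oxy]-1-[(R)-2-methyloxiran-2-yl]ethan-1-ol
Conditions: Ti(OiPr)4 (10 mol %), L-(+)-diisopropyl tartrate (15 mol %), t-BuOOH (0.45 equiv), 4 Å MS, CH2Cl2, −20 °C
Reagents that add atoms: tert-butyl hydroperoxide, CC(C)(C)OO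
Why: Sharpless kinetic resolution by asymmetric epoxidation should epoxidise only the (R)-alcohol with L-(+)-tartrate and do so erythro-selectively, so C5 is set by enantiomer selection and C4 by oxygen delivery to one alkene face within the titanium–tartrate complex, while the (S)-alcohol stays behind.

Step 9
Reactants: 13 (S)-2-[(tert-butyldimethylsilyl)oxy]-1-[(R)-2-methyloxiran-2-yl]ethan-1-ol
Product: 14 (2S,3R)-1-[(tert-butyldimethylsilyl)oxy]-3-methylhex-5-ene-2,3-diol
Conditions: CH2=CHMgBr (3 equiv), CuI (10 mol %), THF, −40 → −10 °C; aq NH4Cl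
Reagents that add atoms: vinylmagnesium bromide, C=C[Mg]Br
Why: copper-catalysed Grignard opening of the 2,2-disubstituted epoxide should occur by SN2 attack at the unhindered CH2 terminus, which makes the C3–C2 bond and the allyl group without breaking the C4–O bond, so both stereocentres are retained.

Step 10
Reactants: 14 (2S,3R)-1-[(tert-butyldimethylsilyl)oxy]-3-methylhex-5-ene-2,3-diol
Product: 15 tert-butyl{[(4S,5R)-5-allyl-2,2,5-trimethyl-1,3-dioxolan-4-yl]methoxy}dimethylsilane
Conditions: Me2C(OMe)2, PPTS (cat.), CH2Cl2, rt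
Reagents that add atoms: 2,2-dimethoxypropane, COC(C)(C)OC
Why: acid-catalysed transketalisation closes the dioxolane over the secondary/tertiary 1,2-diol, which places the allyl group and C6 cis on the five-membered ring, and the primary silyl ether should survive the mild acid.

Step 11
Reactants: 15 tert-butyl{[(4S,5R)-5-allyl-2,2,5-trimethyl-1,3-dioxolan-4-yl]methoxy}dimethylsilane
Product: 16 [(4S,5R)-5-allyl-2,2,5-trimethyl-1,3-dioxolan-4-yl]methanol
Conditions: TBAF, THF, 0 °C → rt
Reagents that add atoms: none
Why: fluoride-driven desilylation frees the primary alcohol while acetonide and alkene are inert.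

Step 12
Reactants: 16 [(4S,5R)-5-allyl-2,2,5-trimethyl-1,3-dioxolan-4-yl]methanol
Product: 17 (4R,5R)-5-allyl-2,2,5-trimethyl-1,3-dioxolane-4-carbaldehyde
Conditions: Dess–Martin periodinane, pyridine, CH2Cl2, 0 °C → rt
Reagents that add atoms: none
Why: Dess–Martin oxidation under buffered, non-basic conditions should give the α-alkoxy aldehyde (C6) without epimerising C5, and the aldehyde is used at once.

Step 13
Reactants: 10 (R)-4-benzyl-3-[(R)-5-methylhept-6-enoyl]oxazolidin-2-one; 17 (4R,5R)-5-allyl-2,2,5-trimethyl-1,3-dioxolane-4-carbaldehyde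
Product: 20 (R)-4-benzyl-3-{(2R,3R)-3-[(4S,5R)-5-allyl-2,2,5-trimethyl-1,3-dioxolan-4-yl]-3-hydroxy-2-[(R)-3-methylpent-4-en-1-yl]propanoyl}oxazolidin-2-one, via dibutylboron enolate 18 (not isolated), via boron aldolate 19 (not isolated)
Conditions: Bu2BOTf (1.2 equiv), i-Pr2NEt (1.3 equiv), CH2Cl2, −78 → 0 °C; 17, −78 → 0 °C; pH 7 buffer, MeOH, 30% H2O2, 0 °C
Reagents that add atoms: none
Why: Evans syn aldol through the Z-boron enolate and a Zimmerman–Traxler chair, in which the (R)-benzyl auxiliary shields one enolate face, should set C7 (R) and C6 (R) with the 6,7-syn relationship, the auxiliary having to override the weaker Cornforth preference of the α-alkoxy aldehyde for the opposite face.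

Step 14
Reactants: 20 aldol adduct
Product: 21 methyl (2R,3R)-3-[(4S,5R)-5-allyl-2,2,5-trimethyl-1,3-dioxolan-4-yl]-3-hydroxy-2-[(R)-3-methylpent-4-en-1-yl]propanoate
Conditions: NaOMe (0.5 equiv), MeOH/CH2Cl2, −10 °C
Reagents that add atoms: methanol, CO
Why: methoxide transesterification at the exocyclic imide carbonyl releases the auxiliary, and a short cold exposure should avoid retro-aldol cleavage and epimerisation at C7.

Step 15
Reactants: 21 methyl ester
Product: 23 (1R,2R,5R)-1-[(4S,5R)-5-allyl-2,2,5-trimethyl-1,3-dioxolan-4-yl]-2-(2-hydroxypropan-2-yl)-5-methylhept-6-en-1-ol (acyclic diene diol), via methyl ketone 22 (not isolated)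
Conditions: MeMgBr (5 equiv), THF, −20 → 0 °C; aq NH4Cl
Reagents that add atoms: methylmagnesium bromide, C[Mg]Br
Why: twofold Grignard addition to the ester builds the C11 dimethyl carbinol, the magnesium alkoxide at O6 formed first being slow to undergo retro-aldol at this temperature and no stereocentre being created.

Step 16
Reactants: 23 acyclic diene diol
Product: 24 ten-membered C1=C2 (Z) cycloalkene with cis-fused 4,5-O-isopropylidene; 6-OH; 7-(2-hydroxypropan-2-yl); 4- and 10-methyl; (4R,5S,6R,7R,10R)
Conditions: second-generation Grubbs catalyst RuCl2(=CHPh)(H2IMes)(PCy3) (10 mol %, added by syringe pump), 1,4-benzoquinone (20 mol %), toluene (0.5 mM), 80 °C, argon sparge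
Reagents that add atoms: none
Why: The ruthenium benzylidene exchanges onto the unbranched allyl terminus (C2) to give a ruthenium alkylidene, which adds to the C10 vinyl group by [2+2] cycloaddition, and cycloreversion of the ruthenacyclobutane releases the ring with the new C1=C2 bond and ethene. The closest known reaction type is ring-closing metathesis of conformationally constrained 1,ω-dienes to ten-membered carbocycles and decanolides. The ten-membered ring is the only ring closed, by intramolecular alkene–alkene metathesis between the two terminal olefins. No stereocentre is created, and the alkene geometry is without consequence because the bond is hydrogenated in step 17. The step needs cyclisation to outrun acyclic diene metathesis oligomerisation: the cis-dioxolane holds the C3 and C6 arms on one face of a five-membered ring and the substituents on C6 and C7 add gauche turns, so the chain ends are pre-folded, while high dilution, slow catalyst addition and removal of ethene favour the monomeric ring. Benzoquinone is added to suppress ruthenium hydride-mediated alkene migration, which would lead to ring-contracted products or erode C10.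

Step 17
Reactants: 24 ten-membered cycloalkene
Product: 25 saturated ten-membered ring with cis-fused 4,5-O-isopropylidene; 6-OH; 7-(2-hydroxypropan-2-yl); 4- and 10-methyl; (4R,5S,6R,7R,10S)
Conditions: H2 (1 atm), PtO2 (5 mol %), EtOAc, rt
Reagents that add atoms: none
Why: heterogeneous catalytic hydrogenation of the disubstituted ring alkene over platinum, chosen over palladium to limit alkene migration toward C10, should saturate C1–C2 without touching any stereocentre.

Step 18
Reactants: 25 saturated diol acetonide; 26 angelic acid [(Z)-2-methylbut-2-enoic acid]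
Product: 28 6-O-angeloyl derivative of 25 [(4R,5S,6R,7R,10S); O6 carries (Z)-2-methylbut-2-enoyl], via angelic mixed anhydride 27 (not isolated)
Conditions: 26, 2,4,6-Cl3C6H2COCl, Et3N, toluene, rt; then 25, toluene, 80 °C
Reagents that add atoms: none
Why: Yamaguchi-type mixed-anhydride esterification run without a nucleophilic catalyst should acylate only the secondary C6 hydroxyl (the tertiary C11 hydroxyl is inert and the shielded trichlorobenzoyl carbonyl is not attacked) and should keep the Z geometry of the angeloyl unit.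

Step 19
Reactants: 28 angelate acetonide
Product: 29 CNP0130723.1, (1R,2S,3R,7S,10R)-2,3-dihydroxy-10-(2-hydroxypropan-2-yl)-3,7-dimethylcyclodecyl (2Z)-2-methylbut-2-enoate
Conditions: AcOH/H2O (4:1), 40 °C
Reagents that add atoms: none
Why: acid-catalysed acetonide hydrolysis under mild, base-free conditions should free the C4/C5 diol while the angelate neither migrates nor isomerises and the tertiary alcohols do not eliminate.

**Compound list**

1 | (R)-β-citronellene, (R)-3,7-dimethylocta-1,6-diene | C=C[C@H](C)CCC=C(C)C | starting material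
2 | (3R)-6,7-epoxy-3,7-dimethyloct-1-ene (epoxide epimers) | C=C[C@H](C)CCC1OC1(C)C | intermediate
3 | (6R)-2,6-dimethyloct-7-ene-2,3-diol (not isolated) | C=C[C@H](C)CCC(O)C(C)(C)O | intermediate
4 | (R)-4-methylhex-5-enal | C=C[C@H](C)CCC=O | intermediate
5 | (R)-1-methoxy-5-methylhepta-1,6-diene (E/Z) | C=C[C@H](C)CCC=COC | intermediate
6 | (R)-5-methylhept-6-enal | C=C[C@H](C)CCCC=O | intermediate
7 | (R)-5-methylhept-6-enoic acid | C=C[C@H](C)CCCC(=O)O | intermediate
8 | (R)-4-benzyloxazolidin-2-one | O=C1OC[C@@H](Cc2ccccc2)N1 | starting material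
9 | (R)-5-methylhept-6-enoic pivalic anhydride (not isolated) | C=C[C@H](C)CCCC(=O)OC(=O)C(C)(C)C | intermediate
10 | (R)-4-benzyl-3-[(R)-5-methylhept-6-enoyl]oxazolidin-2-one | C=C[C@H](C)CCCC(=O)N1[C@H](Cc2ccccc2)COC1=O | intermediate
11 | (tert-butyldimethylsilyloxy)acetaldehyde | O=CCO[Si](C)(C)C(C)(C)C | starting material
12 | racemic 1-[(tert-butyldimethylsilyl)oxy]-3-methylbut-3-en-2-ol | C=C(C)C(O)CO[Si](C)(C)C(C)(C)C | intermediate
13 | (S)-2-[(tert-butyldimethylsilyl)oxy]-1-[(R)-2-methyloxiran-2-yl]ethan-1-ol | C[C@@]1(CO1)[C@@H](O)CO[Si](C)(C)C(C)(C)C | intermediate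
14 | (2S,3R)-1-[(tert-butyldimethylsilyl)oxy]-3-methylhex-5-ene-2,3-diol | C=CC[C@@](C)(O)[C@@H](O)CO[Si](C)(C)C(C)(C)C | intermediate
15 | tert-butyl{[(4S,5R)-5-allyl-2,2,5-trimethyl-1,3-dioxolan-4-yl]methoxy}dimethylsilane | C=CC[C@@]1(C)OC(C)(C)O[C@H]1CO[Si](C)(C)C(C)(C)C | intermediate
16 | [(4S,5R)-5-allyl-2,2,5-trimethyl-1,3-dioxolan-4-yl]methanol | C=CC[C@@]1(C)OC(C)(C)O[C@H]1CO | intermediate
17 | (4R,5R)-5-allyl-2,2,5-trimethyl-1,3-dioxolane-4-carbaldehyde | C=CC[C@@]1(C)OC(C)(C)O[C@H]1C=O | intermediate
18 | (Z)-dibutylboron enolate of 10 (not isolated) | C=C[C@H](C)CC/C=C(\OB(CCCC)CCCC)N1[C@H](Cc2ccccc2)COC1=O | intermediate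
19 | dibutylboron aldolate of 20 (not isolated) | C=C[C@H](C)CC[C@@H](C(=O)N1[C@H](Cc2ccccc2)COC1=O)[C@@H](OB(CCCC)CCCC)[C@@H]1OC(C)(C)O[C@]1(C)CC=C | intermediate
20 | (R)-4-benzyl-3-{(2R,3R)-3-[(4S,5R)-5-allyl-2,2,5-trimethyl-1,3-dioxolan-4-yl]-3-hydroxy-2-[(R)-3-methylpent-4-en-1-yl]propanoyl}oxazolidin-2-one | C=C[C@H](C)CC[C@@H](C(=O)N1[C@H](Cc2ccccc2)COC1=O)[C@@H](O)[C@@H]1OC(C)(C)O[C@]1(C)CC=C | intermediate
21 | methyl (2R,3R)-3-[(4S,5R)-5-allyl-2,2,5-trimethyl-1,3-dioxolan-4-yl]-3-hydroxy-2-[(R)-3-methylpent-4-en-1-yl]propanoate | C=C[C@H](C)CC[C@@H](C(=O)OC)[C@@H](O)[C@@H]1OC(C)(C)O[C@]1(C)CC=C | intermediate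
22 | (3R,4R)-4-[(4S,5R)-5-allyl-2,2,5-trimethyl-1,3-dioxolan-4-yl]-4-hydroxy-3-[(R)-3-methylpent-4-en-1-yl]butan-2-one (not isolated) | C=C[C@H](C)CC[C@@H](C(C)=O)[C@@H](O)[C@@H]1OC(C)(C)O[C@]1(C)CC=C | intermediate
23 | (1R,2R,5R)-1-[(4S,5R)-5-allyl-2,2,5-trimethyl-1,3-dioxolan-4-yl]-2-(2-hydroxypropan-2-yl)-5-methylhept-6-en-1-ol (metathesis precursor) | C=C[C@H](C)CC[C@@H](C(C)(C)O)[C@@H](O)[C@@H]1OC(C)(C)O[C@]1(C)CC=C | intermediate
24 | ten-membered C1=C2 (Z) cycloalkene, 4,5-O-isopropylidene, 6-OH, 7-(2-hydroxypropan-2-yl), (4R,5S,6R,7R,10R) | O[C@@H]1[C@H](C(C)(C)O)CC[C@@H](C)/C=C\C[C@@](C)(OC(C)(C)O2)[C@H]12 | intermediate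
25 | saturated ten-membered ring, 4,5-O-isopropylidene, 6-OH, 7-(2-hydroxypropan-2-yl), (4R,5S,6R,7R,10S) | O[C@@H]1[C@H](C(C)(C)O)CC[C@@H](C)CCC[C@@](C)(OC(C)(C)O2)[C@H]12 | intermediate
26 | angelic acid, (Z)-2-methylbut-2-enoic acid | C/C=C(/C)C(=O)O | starting material
27 | (Z)-2-methylbut-2-enoic 2,4,6-trichlorobenzoic anhydride (not isolated) | C/C=C(/C)C(=O)OC(=O)c1c(Cl)cc(Cl)cc1Cl | intermediate
28 | 6-O-angeloyl derivative of 25, (4R,5S,6R,7R,10S) | C/C=C(/C)C(=O)O[C@@H]1[C@H](C(C)(C)O)CC[C@@H](C)CCC[C@@](C)(OC(C)(C)O2)[C@H]12 | intermediate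
29 | CNP0130723.1, (1R,2S,3R,7S,10R)-2,3-dihydroxy-10-(2-hydroxypropan-2-yl)-3,7-dimethylcyclodecyl (2Z)-2-methylbut-2-enoate | C/C=C(/C)C(=O)O[C@@H]1[C@H](C(C)(C)O)CC[C@@H](C)CCC[C@@](C)(O)[C@H]1O | target

**Totals**

Total step count: 19 (steps 1–6 to imide 10, steps 7–12 to aldehyde 17, steps 13–19 after their union).
Longest linear sequence: 13 steps (1 → 10 → 29, or equally 11 → 17 → 29).

**Steps most likely to fail**

1. Step 16 (ring-closing metathesis). Intermolecular metathesis may oligomerise the diene, or the catalyst may decompose, before the strained ten-membered ring closes. The fallback makes the same C1=C2 bond by carbonyl coupling and sets out from 23. Both hydroxyls are silylated (Et3SiOTf, 2,6-lutidine, CH2Cl2, 0 °C) to the bis(triethylsilyl) ether F1. Ozonolysis of both terminal alkenes (O3, CH2Cl2, −78 °C; PPh3) should give the C1,C2-dialdehyde F2. Intramolecular McMurry coupling with low-valent titanium (TiCl3(DME)1.5, Zn–Cu couple, DME, reflux, slow addition), a known route to ten-membered cycloalkenes, should give the bis(triethylsilyl) cycloalkene F3. TBAF in THF then brings the route back at 24.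

2. Step 13 (Evans aldol). Facial selectivity may erode through mismatched double stereodifferentiation, because the auxiliary demands attack on the aldehyde face that the Cornforth preference of the α-alkoxy aldehyde disfavours. The fallback sets C7 by acylation and C6 by reduction and sets out from 17 and 7. Pinnick oxidation of 17 gives (4R,5R)-5-allyl-2,2,5-trimethyl-1,3-dioxolane-4-carboxylic acid F4, which the Ghosez reagent (1-chloro-N,N,2-trimethylprop-1-en-1-amine, CH2Cl2) converts under neutral conditions into the acid chloride F5. Acid 7 is joined to commercial (S)-4-benzyloxazolidin-2-one (PivCl, Et3N, LiCl) to give the (S)-configured imide F6. Its lithium Z-enolate (LiN(i-Pr)2, THF, −78 °C) should be C-acylated by F5 on the face away from the benzyl group to give the β-keto imide F7, which resists enolisation because of A(1,3) strain. Zn(BH4)2 (CH2Cl2/Et2O, −20 °C) should reduce the ketone through the dicarbonyl zinc chelate, anti to the C7 side chain, to the 6,7-syn β-hydroxy imide F8. NaOMe in MeOH then brings the route back at 21.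

3. Step 18 (angeloylation). Acylation of the hindered C6 hydroxyl may stall, and forcing conditions may isomerise the angeloyl unit from Z to E. The fallback builds the Z-alkene on the ester and sets out from 25. Esterification with 2-[bis(2,2,2-trifluoroethoxy)phosphoryl]propanoic acid (EDC·HCl, DMAP, CH2Cl2) gives the phosphonopropionate F9. Still–Gennari olefination (KN(SiMe3)2, 18-crown-6, THF, −78 °C; acetaldehyde) should give the Z-configured 2-methylbut-2-enoate, which is 28, where the route is rejoined.

**Further compounds**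

F1 | step 16 | bis(triethylsilyl) ether of 23 | C=C[C@H](C)CC[C@@H](C(C)(C)O[Si](CC)(CC)CC)[C@@H](O[Si](CC)(CC)CC)[C@@H]1OC(C)(C)O[C@]1(C)CC=C
F2 | step 16 | C1,C2-dialdehyde from ozonolysis of F1 | O=C[C@H](C)CC[C@@H](C(C)(C)O[Si](CC)(CC)CC)[C@@H](O[Si](CC)(CC)CC)[C@@H]1OC(C)(C)O[C@]1(C)CC=O
F3 | step 16 | bis(triethylsilyl) ether of 24 | CC[Si](CC)(CC)O[C@@H]1[C@H](C(C)(C)O[Si](CC)(CC)CC)CC[C@@H](C)/C=C\C[C@@](C)(OC(C)(C)O2)[C@H]12
F4 | step 13 | (4R,5R)-5-allyl-2,2,5-trimethyl-1,3-dioxolane-4-carboxylic acid | C=CC[C@@]1(C)OC(C)(C)O[C@H]1C(=O)O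
F5 | step 13 | (4R,5R)-5-allyl-2,2,5-trimethyl-1,3-dioxolane-4-carbonyl chloride | C=CC[C@@]1(C)OC(C)(C)O[C@H]1C(Cl)=O
F6 | step 13 | (S)-4-benzyl-3-[(R)-5-methylhept-6-enoyl]oxazolidin-2-one | C=C[C@H](C)CCCC(=O)N1[C@@H](Cc2ccccc2)COC1=O
F7 | step 13 | β-keto imide, (S)-4-benzyl-3-{(2R)-2-[(4R,5R)-5-allyl-2,2,5-trimethyl-1,3-dioxolane-4-carbonyl]-5-methylhept-6-enoyl}oxazolidin-2-one with (5R) side-chain centre | C=C[C@H](C)CC[C@@H](C(=O)N1[C@@H](Cc2ccccc2)COC1=O)C(=O)[C@@H]1OC(C)(C)O[C@]1(C)CC=C
F8 | step 13 | 6,7-syn β-hydroxy imide, the (S)-auxiliary analogue of 20 | C=C[C@H](C)CC[C@@H](C(=O)N1[C@@H](Cc2ccccc2)COC1=O)[C@@H](O)[C@@H]1OC(C)(C)O[C@]1(C)CC=C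
F9 | step 18 | 6-O-{2-[bis(2,2,2-trifluoroethoxy)phosphoryl]propanoyl} derivative of 25 | CC(C(=O)O[C@@H]1[C@H](C(C)(C)O)CC[C@@H](C)CCC[C@@](C)(OC(C)(C)O2)[C@H]12)P(=O)(OCC(F)(F)F)OCC(F)(F)F
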